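All runs come from a simulation for substances that don't exist; the scatter is artificial.

Read 10.6% of target at 4.00 min in maple, and take that reading as the clock of this chemistry.

the same everywhere: catalyst 0.32 mol%; added ligand 0.87 mM

|  | substrate | temperature | remark | time |
|---|---|---|---|---|
| maple | 0.050 M | 100 °C | run made earlier |  |
| spring | 0.10 M | 100 °C |  | 12 min |
| dusk | 0.10 M | 70 °C |  | 12 min |
| midnight | 0.10 M | 130 °C |  | 12 min |
| summer | 0.10 M | 40 °C |  | 12 min |

maple run (percent of the substrate charged)

| time / min | target / % |
|---|---|
| 0.333 | 0.7 |
| 0.833 | 2.0 |
| 1.50 | 4.6 |
| 2.50 | 7.4 |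
| 4.00 | 10.6 |

(readings scatter by 0.5 percentage points)

- the earlier runs do not show what temperature does; that part of a forecast is a guess
- no earlier run changes the charge of catalyst; that part of a forecast is a guess

- the flask with the highest amount of target, in percent of the substrate charged ("all alike" if they lie within 1.5 percentage points) (spring / dusk / midnight / summer / all alike)
- final target, as a percentage of the substrate charged, in spring
- final target, as a percentage of the substrate charged, in dusk
- final target, as a percentage of the substrate charged, in midnight
- final target, as a percentage of the substrate charged, in summer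

Compare two times. One is the flask time t, here 12 min. The other is the catalytic time τ = 1/(κc). Here c is the charged catalyst concentration, substrate charge times loading, and κ is read from maple below. Solve both ends. Early, target y grows as t/τ. For the late end, assume that nothing returns, so that y reaches the whole charge. Join the ends with a pseudo-first-order curve:

y = 1 − exp(−t/τ)

Invert this on maple's last reading, where c = 0.160 mM:

κ = 175 L mol⁻¹ min⁻¹

Call κ the apparent rate constant per catalyst at 100 °C, a reading from maple that carries its scatter.

Spring holds twice maple's substrate at the same loading, so its c doubles too:

τ = 17.8 min, t/τ = 0.672, y = 48.9%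

τ is longer than t, so the curve puts the end of spring on its bend. This reckoning is mine. It gives no figure for the other flasks, since maple shows nothing of temperature.

The forecast names midnight as highest: spring 32%, dusk 7%, midnight 55%, summer 1%. It says: “Temperature is a guess”. My spring figure stands higher than its figure.

The flasks give spring as highest, with 36.0%; dusk gives 18.8%, midnight 21.5%, summer 5.06%. My 48.9% stands above the target in spring, and 12.1% of the charge stands there as isomer of the product. Now read summer through the same curve. Its c equals spring's, so its target puts the apparent κ at 40 °C below the κ read from maple, by a factor f = 13.0.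

    substrate + catalyst ⇌ target + catalyst, rate k1*[substrate]*[catalyst] forward; the back reaction follows from the equilibrium constant (K = 1.20, k = 280 L mol⁻¹ min⁻¹, Ea = 43.0 kJ mol⁻¹, ΔH = −59.0 kJ mol⁻¹)
    target ⇌ isomer of the product (K = 0.350, k = 0.140 min⁻¹, Ea = 95.0 kJ mol⁻¹, ΔH = −18.0 kJ mol⁻¹)
    catalyst + added ligand ⇌ idle complex, settled at all times (K = 500 L mol⁻¹, ΔH = −2.00 kJ mol⁻¹)
    isomer of the product ⇌ substrate (k = 0.0320 min⁻¹, Ea = 110 kJ mol⁻¹)
    (constants at 100 °C)

Take a neighbour flask: summer with 0.25 M of substrate at the same loading. Then t/τ = 0.130 and y = 12.2%. The flask gives 12.7%.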